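The earlier runs and the new flask are calculated with constants of no real substance, and the scatter is random.

A single-handed free catalyst stood in the alpha flask with a racemate and reagent, and I wanted to know what more catalyst buys at 20 % conversion, reached at 0.471 min.

in all of them: left-handed substrate 0.15 M; right-handed substrate 0.15 M

|  | reagent | free catalyst | remark |
|---|---|---|---|
| alpha | 0.45 M | 3 mM | the very flask that is asked about, followed so far |
| flask | 0.450 M | 3.0 mM |  |

- alpha (time / min: left-handed product / %, left-handed substrate / %): 0.417: 13.9, 35.7; 0.667: 19.4, 29.6; 0.833: 23.5, 26.7; 1.33: 32.1, 18.8; 2.00: 36.9, 12.5; 3.00: 42.3, 7.5; 5.00: 45.8, 4.0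

(scatter of a reading: 0.5 percentage points)

- apparent order in free catalyst when 20 % of the left-handed substrate and right-handed substrate together are converted (percent change of the rate of making left-handed product for one percent more free catalyst charged)
- apparent order in reagent when 20 % of the left-handed substrate and right-handed substrate together are converted (percent change of the rate of making left-handed product for one percent more reagent charged)
- factor on the rate of making left-handed product when 20 % of the left-handed substrate and right-handed substrate together are converted if free catalyst is charged twice over

- free catalyst is single-handed; left-handed substrate and right-handed substrate are mirror images of each other, charged as a racemate, each of them at the stated concentration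
- no earlier run changes the charge of free catalyst; that part of a forecast is a guess
- no earlier run changes the charge of reagent; that part of a forecast is a guess

I counted the reagent left from left-handed product alone and divided the pseudo-first-order constant of left-handed substrate by that fraction. This activity read 0.847 min⁻¹ over the first stretch and 0.791 min⁻¹ up to 2.00 min, so I took order one in reagent. Then it read 0.694 min⁻¹ and 0.445 min⁻¹, which gives 0.296 min⁻¹ for the fade rate, the fall of the activity's logarithm per minute between those last stretches. That is a reading, and it carries the scatter of the late points.

If the fade follows conversion, doubled catalyst meets the same state, so the floor is a factor 2, order 1. If it follows the clock, a doubled charge with no fade gives the ceiling, 2.30, order 1.20. Tightened, that charge arrives in half the time and fades that long, giving 2.14, order 1.10, which I committed to, guessing that the catalyst works singly.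

The forecast gave order 0.95 in free catalyst, order 0.95 in reagent and a factor 1.9 on doubling (“Doubling gives just under 2”), below my floor.

The flask gave order 1.1 in free catalyst, order 1.0 in reagent and a factor 2.16 on doubling, above my floor and below the ceiling.

    reagent + catalyst intermediate B → free catalyst + right-handed product (k = 1.30 M⁻¹ s⁻¹)
    reagent + catalyst intermediate A → free catalyst + left-handed product (k = 3.60 M⁻¹ s⁻¹)
    free catalyst ⇌ dormant form (K = 7.60, k = 0.0140 s⁻¹)
    free catalyst + right-handed substrate ⇌ catalyst intermediate B (K = 16.0 M⁻¹, k = 4.40 M⁻¹ s⁻¹)
    free catalyst + left-handed substrate ⇌ catalyst intermediate A (K = 19.0 M⁻¹, k = 27.0 M⁻¹ s⁻¹)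

At 1.20 min the flask held 20.2 % left-handed substrate, 29.6 % left-handed product and 29.7 % of its catalyst as dormant form, and from then to 6.00 min the logarithm of the catalyst share outside the dormant form fell by 0.232 min⁻¹, beside my fade rate of 0.296 min⁻¹. By 12.0 min left-handed substrate stood at 0.879 %, the dormant form at 82.9 %, and reagent went to left-handed product at 0.19 of its rate to right-handed product.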